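**Plan**
- Numbering: ring A = C1, C2, C3, C4, C4a, C8a (ester on C1, methyl on C2). Ring B = C4a, C5, C6, C7, C8, C8a. C19 and C20 are the methyl carbons on C4a and C8a. β is their face, α the opposite one.
- Enabling feature: C19 and C20 stand cis on the two adjacent quaternary carbons of the bond shared by rings A and B. Joined C19–C20, they are a two-carbon unit that one alkene can deliver across a C4a=C8a enone whose carbonyl is C5.
- Cuts, in retrosynthetic order: the acetate and glyceryl C–O bonds; C5–C1' (side chain); a reconnected C19–C20 bond (glycol cleavage, CHO to CH3); C4a–C19 and C8a–C20 ([2+2]); C1–C8a (ring A); C4–C4a; C1–C2.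
- Forward: ring B is bought as cyclohexane-1,3-dione and the C1–C4 chain is hung on C4a. Ring A closes at C1–C8a, the cyclobutane is added and cut open, and then the side chain and finally the glyceride are joined.
- Stereochemistry: C2 comes from an amine-catalysed Michael addition. C4a and C8a follow from C2 through the ring A half-chair in the photocycloaddition. C1 is set by late equilibration; until then it stays a geminal diester, because a C1–H beside the enone would be a labile vinylogous β-keto ester centre. The glycerol carbon comes from (R)-solketal.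

Key step: step 5

Remark: the carbonate of 10 is drawn over ring B, but either orientation serves because C19 and C20 lose their stereochemistry in step 7. Compound 22 is an epimer mixture and is written without configuration at C1.

**Route**

Step 1
Reactants: 1 dimethyl malonate; 2 (E)-but-2-enal (crotonaldehyde)
Product: 3 dimethyl 2-[(2R)-4-oxobutan-2-yl]propanedioate
Conditions: (S)-2-[diphenyl(trimethylsilyloxy)methyl]pyrrolidine (10 mol %), PhCO2H (10 mol %), EtOH, 0 °C
Reagents that add atoms: none
Why: Iminium-catalysed asymmetric Michael addition of a malonate to an enal; the CPh2(OSiMe3) group covers one face of the s-trans E-iminium ion, so the malonate should enter from the open face and set the (R) centre that becomes C2.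

Step 2
Reactants: 3 aldehyde diester; 4 cyclohexane-1,3-dione
Product: 6 dimethyl 2-[(2R)-4-(2,6-dioxocyclohexyl)butan-2-yl]propanedioate, via alkylidene dione 5 (not isolated)
Conditions: diethyl 2,6-dimethyl-1,4-dihydropyridine-3,5-dicarboxylate (1.05 equiv), L-proline (20 mol %), CH2Cl2, rt
Reagents that add atoms: none
Why: Three-component reductive alkylation: proline-catalysed Knoevenagel condensation gives 5, a strong acceptor that takes up hydride from the Hantzsch dihydropyridine faster than a second dione can add, and the C2 centre, two carbons from the aldehyde, is not involved.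

Step 3
Reactants: 6 2-alkyl dione
Product: 7 dimethyl 2-[(2R)-4-(2-chloro-6-oxocyclohex-1-en-1-yl)butan-2-yl]propanedioate
Conditions: (COCl)2 (1.3 equiv), DMF (cat.), CH2Cl2, 0 °C → rt
Reagents that add atoms: oxalyl chloride, O=C(Cl)C(=O)Cl
Why: Conversion of a vinylogous acid into its vinylogous acid chloride (Vilsmeier-type activation of the enol, then chloride addition–elimination); the dione is symmetric, so only one β-chloro enone can form, and the malonate is inert to the reagent.

Step 4
Reactants: 7 β-chloro enone
Product: 8 dimethyl (2R)-2-methyl-5-oxo-3,4,5,6,7,8-hexahydronaphthalene-1,1(2H)-dicarboxylate (bicyclic C4a=C8a enone, C5 ketone, C1 geminal diester, 2α-methyl)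
Conditions: NaH (1.1 equiv), THF–DMF, 0 → 50 °C
Reagents that add atoms: none
Why: Conjugate addition–elimination (vinylogous acyl substitution) of a malonate anion on a β-chloro enone, run as a 6-endo-trig closure of ring A that forms C1–C8a; one equivalent of base finds only the malonate C–H, loss of chloride makes the closure irreversible, and no stereocentre arises because C1 carries two identical esters.

Step 5
Reactants: 8 bicyclic enone diester; 9 vinylene carbonate (1,3-dioxol-2-one)
Product: 10 [4.4.2]propellane carbonate: cyclobutane C4a–C19–C20–C8a on the β face (anti to the 2α-methyl), cis cyclic carbonate on C19/C20 lying over ring B, C5 ketone, C1 geminal dimethyl ester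
Conditions: 9 (10 equiv), hν (medium-pressure Hg lamp, Pyrex, λ > 300 nm), CH2Cl2, −20 °C
Reagents that add atoms: none
Why: Irradiation populates the enone triplet (n,π* absorption, intersystem crossing), which bonds to the alkene to give a triplet 1,4-biradical that closes after spin inversion; the reaction type is the enone–alkene [2+2] photocycloaddition, known for bicyclo[4.4.0]dec-1(6)-en-2-ones (propellane formation) and for vinylene carbonate as the alkene. The one ring closed is the cyclobutane, built intermolecularly by two successive C–C bonds (C4a–C19 and C8a–C20), the second by collapse of the biradical; because three rings then share the C4a–C8a bond, both new bonds must leave from the same face, which fixes the two quaternary centres as a cis pair. The face is decided by C2: in the ring A half-chair with the C2 methyl equatorial, one C1 ester stands pseudoaxial on the α face beside C8a and the β face carries only hydrogens, whereas the flipped half-chair has an ester over the β face and the axial methyl over the α face and is hindered on both sides, so addition should run on the β face, anti to the methyl. C19 and C20 are cis to each other because the alkene is held in a five-membered ring, and the orientation of the carbonate over the flatter ring B is without consequence since both carbinol centres vanish in step 7. Head-to-head and head-to-tail isomers cannot exist because both alkene carbons of 9 are equivalent; chemoselectivity rests on light that only the enone absorbs and on the excess of 9, and the quaternary C1 offers no acidic γ-hydrogen, so neither epimerisation nor deconjugation can erode the substrate.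

Step 6
Reactants: 10 propellane ketone
Product: 11 C5 ethylene ketal of 10 (5,5-ethylenedioxy propellane carbonate)
Conditions: Me3SiOCH2CH2OSiMe3 (3 equiv), Me3SiOTf (10 mol %), CH2Cl2, −78 → −20 °C
Reagents that add atoms: 1,2-bis(trimethylsilyloxy)ethane, C[Si](C)(C)OCCO[Si](C)(C)C
Why: Aprotic ketalisation with the bis-silyl ether of glycol masks C5, since a free ketone would let the cyclobutanol of step 7 open by retro-aldol (de Mayo-type) cleavage of C4a–C19 and would turn the later C19 aldehyde into a β-keto aldehyde prone to deformylation; the low temperature and the electron-poor cyclobutane guard against acid-induced skeletal shifts.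

Step 7
Reactants: 11 ketal carbonate
Product: 13 dimethyl 4aβ,8aβ-diformyl-5,5-ethylenedioxy-2α-methyl-cis-decalin-1,1-dicarboxylate, via cyclobutanediol 12 (not isolated)
Conditions: K2CO3 (0.2 equiv), MeOH, 0 °C; then pH 7 phosphate buffer, NaIO4 (1.5 equiv), THF–H2O, rt
Reagents that add atoms: none
Why: Base-catalysed transesterification frees the cis-diol and periodate glycol cleavage then breaks C19–C20 with release of ring strain; both aldehydes sit on quaternary carbons and cannot enolise, so C4a and C8a are safe.

Step 8
Reactants: 13 dialdehyde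
Product: 14 bis(p-toluenesulfonylhydrazone) of 13 (both C=N bonds E)
Conditions: TsNHNH2 (2.5 equiv), MeOH–THF, rt → 45 °C
Reagents that add atoms: p-toluenesulfonohydrazide, Cc1ccc(cc1)S(=O)(=O)NN
Why: Hydrazone condensation, which aldehydes undergo without added acid so that the ketal is spared; the quaternary C4a and C8a exclude Paal–Knorr-type aromatisation of the 1,4-dicarbonyl unit.

Step 9
Reactants: 14 bis(tosylhydrazone)
Product: 16 dimethyl 5,5-ethylenedioxy-2α,4aβ,8aβ-trimethyl-cis-decalin-1,1-dicarboxylate, via bis(N-boryl)hydrazine 15 (not isolated)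
Conditions: catecholborane (5 equiv), CHCl3, −10 → 0 °C; then NaOAc·3H2O, reflux
Reagents that add atoms: catecholborane, B1Oc2ccccc2O1 (its boryl group stays in intermediate 15 only)
Why: Caglioti-type deoxygenation (hydride addition to C=N, loss of sulfinate, loss of N2 from the alkyldiazene) turns each CH=N into CH3 under near-neutral conditions that esters and ketal tolerate; no stereocentre is touched and no alkene or ketone is present that could trap a transient C19 or C20 radical.

Step 10
Reactants: 16 dimethyl ketal
Product: 17 dimethyl 2α,4aβ,8aβ-trimethyl-5-oxo-cis-decalin-1,1-dicarboxylate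
Conditions: 1 M HCl, THF, rt → 40 °C
Reagents that add atoms: water, O
Why: Acid-catalysed ketal hydrolysis, helped by relief of crowding next to C4a; the hindered methyl esters are inert and C4a is quaternary, so nothing can epimerise.

Step 11
Reactants: 17 ketone
Product: 18 C5=C6 enol triflate of 17
Conditions: KN(SiMe3)2 (1.1 equiv), THF, −78 °C; then PhNTf2 (1.2 equiv), −78 → 0 °C
Reagents that add atoms: N-phenylbis(trifluoromethanesulfonimide), O=S(=O)(N(c1ccccc1)S(=O)(=O)C(F)(F)F)C(F)(F)F
Why: Enolate O-sulfonylation; enolisation can only go toward C6 because C4a is quaternary and C1 bears no hydrogen, so the position of the final ring alkene is fixed here.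

Step 12
Reactants: 18 enol triflate; 19 5-bromo-2-methylpent-2-ene
Product: 21 dimethyl (2R,4aR,8aS)-2,4a,8a-trimethyl-5-(4-methylpent-3-en-1-yl)-3,4,4a,7,8,8a-hexahydronaphthalene-1,1(2H)-dicarboxylate, via homoprenylzinc bromide 20 (not isolated)
Conditions: 19, Zn dust, LiCl, THF, 40 °C; then 18, PdCl2(dppf) (5 mol %), THF, 55 °C
Reagents that add atoms: zinc, [Zn] (stays in intermediate 20 only)
Why: Negishi sp2–sp3 cross-coupling (oxidative addition of the triflate to zerovalent palladium, transmetallation from zinc, reductive elimination); the wide-bite-angle dppf ligand holds back β-hydride elimination and the alkylzinc halide leaves the esters alone.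

Step 13
Reactants: 21 geminal diester
Product: 22 methyl 2α,4aβ,8aβ-trimethyl-5-(4-methylpent-3-en-1-yl)-1,2,3,4,4a,7,8,8a-octahydronaphthalene-1-carboxylate, both C1 epimers
Conditions: LiCl (5 equiv), H2O (2 equiv), DMSO, 150 °C
Reagents that add atoms: none
Why: Krapcho dealkoxycarbonylation: chloride attacks a methyl group by SN2, so crowding at the carbonyl is irrelevant, the carboxylate loses CO2 with relief of strain, and water protonates the ester enolate to give C1 as a mixture that step 14 corrects.

Step 14
Reactants: 22 monoester, C1 epimers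
Product: 23 methyl (1S,2R,4aR,8aR)-2,4a,8a-trimethyl-5-(4-methylpent-3-en-1-yl)-1,2,3,4,4a,7,8,8a-octahydronaphthalene-1-carboxylate (1β-ester)
Conditions: NaOMe (5 equiv), MeOH, reflux
Reagents that add atoms: none
Why: Thermodynamic epimerisation through the ester enolate: the 1β-ester has a ring A chair with the ester and the C2 methyl both equatorial, whereas the 1α-ester must place either the ester syn-axial to C5 or the C2 methyl syn-axial to C8, so the equilibrium should lie on the side of the (1S) centre.

Step 15
Reactants: 23 methyl ester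
Product: 24 (1S,2R,4aR,8aR)-2,4a,8a-trimethyl-5-(4-methylpent-3-en-1-yl)-1,2,3,4,4a,7,8,8a-octahydronaphthalene-1-carboxylic acid
Conditions: NaSEt (5 equiv), DMF, 100 °C; then 1 M HCl
Reagents that add atoms: none
Why: SN2 dealkylation of a hindered methyl ester by thiolate, which attacks the methyl carbon and not the shielded carbonyl; the alkenes are inert and C1 already holds its stable configuration.

Step 16
Reactants: 24 acid; 25 (R)-solketal [(4R)-2,2-dimethyl-1,3-dioxolan-4-yl]methanol
Product: 26 [(4S)-2,2-dimethyl-1,3-dioxolan-4-yl]methyl ester of 24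
Conditions: PPh3, diisopropyl azodicarboxylate, THF, 0 °C → rt
Reagents that add atoms: none
Why: Mitsunobu esterification, in which the carboxylate is the nucleophile at the activated primary carbon of 25, so shielding of the acyl carbon does not matter and the dioxolane centre is untouched (only its descriptor changes); any residue of the enantiomeric acid from step 1 becomes a separable diastereomer here.

Step 17
Reactants: 26 acetonide ester
Product: 27 (2S)-2,3-dihydroxypropyl ester of 24
Conditions: AcOH–H2O (4:1), 40 °C
Reagents that add atoms: none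
Why: Mild acid hydrolysis of the isopropylidene acetal; the bulky acyl group is slow to migrate and trisubstituted alkenes tolerate aqueous acetic acid.

Step 18
Reactants: 27 monoacylglycerol
Product: 28 (2S)-3-acetoxy-2-hydroxypropyl (1S,2R,4aR,8aR)-2,4a,8a-trimethyl-5-(4-methylpent-3-en-1-yl)-1,2,3,4,4a,7,8,8a-octahydronaphthalene-1-carboxylate (target)
Conditions: AcCl (1.05 equiv), 2,4,6-collidine, CH2Cl2, −78 °C
Reagents that add atoms: acetyl chloride, CC(=O)Cl
Why: Selective acylation of a primary over a secondary hydroxyl with acetyl chloride and a hindered pyridine base at low temperature, conditions under which acyl migration should stay frozen.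

**Compound list**

1 | dimethyl malonate | COC(=O)CC(=O)OC | starting material
2 | (E)-but-2-enal | C/C=C/C=O | starting material
3 | dimethyl 2-[(2R)-4-oxobutan-2-yl]propanedioate | COC(=O)C(C(=O)OC)[C@H](C)CC=O | intermediate
4 | cyclohexane-1,3-dione | O=C1CCCC(=O)C1 | starting material
5 | dimethyl 2-[(2R)-4-(2,6-dioxocyclohexylidene)butan-2-yl]propanedioate | COC(=O)C(C(=O)OC)[C@H](C)CC=C1C(=O)CCCC1=O | intermediate
6 | dimethyl 2-[(2R)-4-(2,6-dioxocyclohexyl)butan-2-yl]propanedioate | COC(=O)C(C(=O)OC)[C@H](C)CCC1C(=O)CCCC1=O | intermediate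
7 | dimethyl 2-[(2R)-4-(2-chloro-6-oxocyclohex-1-en-1-yl)butan-2-yl]propanedioate | COC(=O)C(C(=O)OC)[C@H](C)CCC1=C(Cl)CCCC1=O | intermediate
8 | bicyclic enone geminal diester | COC(=O)C1(C(=O)OC)[C@H](C)CCC2=C1CCCC2=O | intermediate
9 | vinylene carbonate | O=C1OC=CO1 | starting material
10 | propellane carbonate, C5 ketone | COC(=O)C1(C(=O)OC)[C@H](C)CC[C@]23C(=O)CCC[C@]12[C@H]1OC(=O)O[C@H]13 | intermediate
11 | propellane carbonate, C5 ethylene ketal | COC(=O)C1(C(=O)OC)[C@H](C)CC[C@]23C4(OCCO4)CCC[C@]12[C@H]1OC(=O)O[C@H]13 | intermediate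
12 | propellane cis-C19,C20-diol, C5 ketal | COC(=O)C1(C(=O)OC)[C@H](C)CC[C@]23C4(OCCO4)CCC[C@]12[C@@H](O)[C@H]3O | intermediate
13 | 4aβ,8aβ-dialdehyde, C5 ketal | COC(=O)C1(C(=O)OC)[C@H](C)CC[C@]2(C=O)C3(OCCO3)CCC[C@]12C=O | intermediate
14 | bis(tosylhydrazone) of 13 | COC(=O)C1(C(=O)OC)[C@H](C)CC[C@]2(/C=N/NS(=O)(=O)c3ccc(C)cc3)C3(OCCO3)CCC[C@]12/C=N/NS(=O)(=O)c1ccc(C)cc1 | intermediate
15 | bis(N-boryl-N'-tosylhydrazine) | COC(=O)C1(C(=O)OC)[C@H](C)CC[C@]2(CN(NS(=O)(=O)c3ccc(C)cc3)B3Oc4ccccc4O3)C3(OCCO3)CCC[C@]12CN(NS(=O)(=O)c1ccc(C)cc1)B1Oc2ccccc2O1 | intermediate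
16 | 4aβ,8aβ-dimethyl ketal diester | COC(=O)C1(C(=O)OC)[C@H](C)CC[C@]2(C)C3(OCCO3)CCC[C@]12C | intermediate
17 | 4aβ,8aβ-dimethyl C5 ketone diester | COC(=O)C1(C(=O)OC)[C@H](C)CC[C@]2(C)C(=O)CCC[C@]12C | intermediate
18 | C5=C6 enol triflate diester | COC(=O)C1(C(=O)OC)[C@H](C)CC[C@]2(C)C(OS(=O)(=O)C(F)(F)F)=CCC[C@]12C | intermediate
19 | 5-bromo-2-methylpent-2-ene | CC(C)=CCCBr | starting material
20 | (4-methylpent-3-en-1-yl)zinc bromide | CC(C)=CCC[Zn]Br | intermediate
21 | side-chain-bearing geminal diester | COC(=O)C1(C(=O)OC)[C@H](C)CC[C@]2(C)C(CCC=C(C)C)=CCC[C@]12C | intermediate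
22 | monoester, both C1 epimers | COC(=O)C1[C@H](C)CC[C@]2(C)C(CCC=C(C)C)=CCC[C@]12C | intermediate
23 | (1S)-methyl ester | COC(=O)[C@H]1[C@H](C)CC[C@]2(C)C(CCC=C(C)C)=CCC[C@]12C | intermediate
24 | (1S)-carboxylic acid | OC(=O)[C@H]1[C@H](C)CC[C@]2(C)C(CCC=C(C)C)=CCC[C@]12C | intermediate
25 | (R)-solketal | OC[C@@H]1COC(C)(C)O1 | starting material
26 | solketal ester | CC1(C)OC[C@@H](COC(=O)[C@H]2[C@H](C)CC[C@]3(C)C(CCC=C(C)C)=CCC[C@]23C)O1 | intermediate
27 | (2S)-2,3-dihydroxypropyl ester | OC[C@H](O)COC(=O)[C@H]1[C@H](C)CC[C@]2(C)C(CCC=C(C)C)=CCC[C@]12C | intermediate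
28 | CNP0146255.1 | CC(=O)OC[C@H](O)COC(=O)[C@H]1[C@H](C)CC[C@]2(C)C(CCC=C(C)C)=CCC[C@]12C | target

**Count**

Total step count: 18. The organozinc reagent is made inside step 12.
Longest linear sequence: 18 steps, from 1 and 2 to 28.

**Steps most likely to fail**

**Step 5.**
- What may go wrong: facial selectivity may be poor. The bias from the C2 methyl is relayed only through the ring A half-chair. Capture of the triplet next to the quaternary C1 may also be slow, leaving room for decay and alkene polymerisation.
- Fallback, from 8 back to 23: one ester is removed first so that the other acts as a dedicated screen.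
  - Krapcho dealkoxycarbonylation of 8 (LiCl, wet DMSO, 130 °C) gives the monoester enone epimers F1.
  - Equilibration with DBU and chromatography, with recycling of the trans isomer, deliver the cis (1R,2R) monoester enone F2. Its ester is pseudoaxial on the α face.
  - Irradiation with 9 should give the monoester propellane carbonate F3.
  - The operations of steps 6 to 12 then lead in turn through the ketal F4, the cyclobutanediol F5, the dialdehyde F6, the bis(tosylhydrazone) F7, the bis(N-boryl)hydrazine F8, the dimethyl ketal F9, the ketone F10 and the enol triflate F11.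
  - Coupling of F11 with 20 gives the 1α-methyl ester F12, which the conditions of step 14 convert into 23.

**Step 9 (together with step 8).**
- What may go wrong: the double deoxygenation at two neighbouring neopentyl positions may stall. The mono-hydrazone may cyclise onto the second aldehyde. The intermediate alkylhydrazine nitrogen on C20 may be intercepted by the adjacent C1 ester, giving a lactam.
- Fallback, from 10 back to 21: the side chain is installed before the cyclobutane is opened. C5 then ceases to be a carbonyl, no mask is needed, and sulfur chemistry replaces nitrogen chemistry.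
  - KN(SiMe3)2 and PhNTf2 give the propellane enol triflate F13.
  - Coupling with 20 under PdCl2(dppf) gives the side-chain propellane carbonate F14.
  - K2CO3 in MeOH gives the diol F15, and NaIO4 gives the dialdehyde F16.
  - Ethane-1,2-dithiol with Zn(OTf)2 in CH2Cl2 gives the bis(dithiolane) F17.
  - Desulfurisation with NiCl2·6H2O and NaBH4 in MeOH–THF, which should spare trisubstituted alkenes, gives 21.

**Step 14.**
- What may go wrong: deprotonation of the shielded C1–H may be slow, so that equilibrium is not reached before the ester degrades.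
- Fallback, from 22 back to 24: the epimerisation is moved to the aldehyde level. This also bypasses the ester cleavage of step 15.
  - LiAlH4 (THF, 0 °C) reduces 22 to the primary alcohols F18.
  - Dess–Martin periodinane gives the aldehydes F19.
  - DBU in CH2Cl2 equilibrates the much more acidic centre to the 1β-aldehyde F20.
  - Pinnick oxidation (NaClO2, NaH2PO4, 2-methylbut-2-ene, t-BuOH–H2O) gives 24.

**Further compounds**

F1 | step 5 | monoester enone, both C1 epimers | COC(=O)C1[C@H](C)CCC2=C1CCCC2=O
F2 | step 5 | cis (1R,2R) monoester enone | COC(=O)[C@@H]1[C@H](C)CCC2=C1CCCC2=O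
F3 | step 5 | monoester propellane carbonate | COC(=O)[C@@H]1[C@H](C)CC[C@]23C(=O)CCC[C@]12[C@H]1OC(=O)O[C@H]13
F4 | step 5 | monoester propellane ketal | COC(=O)[C@@H]1[C@H](C)CC[C@]23C4(OCCO4)CCC[C@]12[C@H]1OC(=O)O[C@H]13
F5 | step 5 | monoester cyclobutanediol | COC(=O)[C@@H]1[C@H](C)CC[C@]23C4(OCCO4)CCC[C@]12[C@@H](O)[C@H]3O
F6 | step 5 | monoester dialdehyde | COC(=O)[C@@H]1[C@H](C)CC[C@]2(C=O)C3(OCCO3)CCC[C@]12C=O
F7 | step 5 | monoester bis(tosylhydrazone) | COC(=O)[C@@H]1[C@H](C)CC[C@]2(/C=N/NS(=O)(=O)c3ccc(C)cc3)C3(OCCO3)CCC[C@]12/C=N/NS(=O)(=O)c1ccc(C)cc1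
F8 | step 5 | monoester bis(N-boryl)hydrazine | COC(=O)[C@@H]1[C@H](C)CC[C@]2(CN(NS(=O)(=O)c3ccc(C)cc3)B3Oc4ccccc4O3)C3(OCCO3)CCC[C@]12CN(NS(=O)(=O)c1ccc(C)cc1)B1Oc2ccccc2O1
F9 | step 5 | monoester dimethyl ketal | COC(=O)[C@@H]1[C@H](C)CC[C@]2(C)C3(OCCO3)CCC[C@]12C
F10 | step 5 | monoester C5 ketone | COC(=O)[C@@H]1[C@H](C)CC[C@]2(C)C(=O)CCC[C@]12C
F11 | step 5 | monoester enol triflate | COC(=O)[C@@H]1[C@H](C)CC[C@]2(C)C(OS(=O)(=O)C(F)(F)F)=CCC[C@]12C
F12 | step 5 | 1α-methyl ester (C1 epimer of 23) | COC(=O)[C@@H]1[C@H](C)CC[C@]2(C)C(CCC=C(C)C)=CCC[C@]12C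
F13 | step 9 | propellane enol triflate | COC(=O)C1(C(=O)OC)[C@H](C)CC[C@]23C(OS(=O)(=O)C(F)(F)F)=CCC[C@]12[C@H]1OC(=O)O[C@H]13
F14 | step 9 | side-chain propellane carbonate | COC(=O)C1(C(=O)OC)[C@H](C)CC[C@]23C(CCC=C(C)C)=CCC[C@]12[C@H]1OC(=O)O[C@H]13
F15 | step 9 | side-chain propellane diol | COC(=O)C1(C(=O)OC)[C@H](C)CC[C@]23C(CCC=C(C)C)=CCC[C@]12[C@@H](O)[C@H]3O
F16 | step 9 | side-chain dialdehyde | COC(=O)C1(C(=O)OC)[C@H](C)CC[C@]2(C=O)C(CCC=C(C)C)=CCC[C@]12C=O
F17 | step 9 | side-chain bis(dithiolane) | COC(=O)C1(C(=O)OC)[C@H](C)CC[C@]2(C3SCCS3)C(CCC=C(C)C)=CCC[C@]12C1SCCS1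
F18 | step 14 | C1 hydroxymethyl compound, both C1 epimers | OCC1[C@H](C)CC[C@]2(C)C(CCC=C(C)C)=CCC[C@]12C
F19 | step 14 | C1 aldehyde, both C1 epimers | O=CC1[C@H](C)CC[C@]2(C)C(CCC=C(C)C)=CCC[C@]12C
F20 | step 14 | 1β-aldehyde | O=C[C@H]1[C@H](C)CC[C@]2(C)C(CCC=C(C)C)=CCC[C@]12C
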